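The target is disconnected to one C2-symmetric bis-oxolane. The tetralin half (C1 aryl, C2 CH2OH, C3 carbinol, C4 CH2, fused arene C4a–C8a) is a skeletal isomer of the oxolane half (O1, C2 aryl, C3 CH2OH, C4 benzyl carbinol, C5), with the same carbon backbone and the same configuration at the CH(CH2OH)–C(OH) pair. The bis-oxolane is built two-directionally from bivanillin. Its monotosylate (benzyl ethers on the guaiacyl phenols and the primary alcohols) is treated with acid: only the oxolane on the ring with the free para-phenol ionises at C2–O1, and the neighbouring benzyl arene closes the tetralin C1–C8a bond, setting C1.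

Key step: step 14

Remark: the target is taken exactly as drawn (oxolane 2R,3R,4S with aryl, CH2OH and benzyl groups on one ring face; tetralin 1S,2S,3S); C2 of the oxolanes is therefore set kinetically and kept away from acid while its para-oxygen is electron-releasing, and the primary alcohols of the rearrangement precursor are carried as benzyl ethers so that the phenol monosulfonylation meets no competing primary hydroxyl.

Step 1
Reactants: 1 vanillin (2 equiv)
Product: 2 5,5'-bivanillin (6,6'-dihydroxy-5,5'-dimethoxybiphenyl-3,3'-dicarbaldehyde)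
Conditions: 1 (2 equiv), Na2S2O8 (1.1 equiv), FeSO4·7H2O (cat.), H2O, 80 °C
Reagents that add atoms: vanillin 1 (second molecule), COc1cc(C=O)ccc1O
Why: Oxidative phenol coupling of two molecules of vanillin: the persulfate/iron couple generates the phenoxyl radical, which can dimerise only at C5 (the one free position ortho to OH, the para position being blocked by the formyl group), giving the 5,5'-biaryl bond of the core.

Step 2
Reactants: 2 5,5'-bivanillin
Product: 3 bis-TIPS bivanillin (5,5'-dimethoxy-6,6'-bis(triisopropylsilyloxy)biphenyl-3,3'-dicarbaldehyde)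
Conditions: TIPSCl (2.5 equiv), imidazole (5 equiv), DMF, 50 °C
Reagents that add atoms: triisopropylsilyl chloride (2 equiv incorporated), CC(C)[Si](Cl)(C(C)C)C(C)C
Why: Imidazole-assisted silylation of both phenols; the TIPS ethers survive hydride, alkoxide, peracid and Grignard reagents and are later removed by fluoride without acid, which the cis-configured C2 centres would not tolerate.

Step 3
Reactants: 4 benzyloxyacetaldehyde; 5 methyl acrylate
Product: 6 methyl 4-(benzyloxy)-3-hydroxy-2-methylidenebutanoate (racemic)
Conditions: DABCO (0.5 equiv), dioxane/H2O, rt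
Reagents that add atoms: none
Why: Morita–Baylis–Hillman reaction of an activated α-alkoxy aldehyde with the acrylate; the carbinol centre may be racemic because it is erased in step 5.

Step 4
Reactants: 6 methyl 4-(benzyloxy)-3-hydroxy-2-methylidenebutanoate
Product: 7 methyl 3-acetoxy-4-(benzyloxy)-2-methylidenebutanoate (racemic)
Conditions: Ac2O, pyridine, DMAP (cat.), CH2Cl2, 0 °C → rt
Reagents that add atoms: acetic anhydride, CC(=O)OC(C)=O
Why: DMAP-catalysed acylation of the secondary allylic alcohol installs the leaving group for allylic substitution.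

Step 5
Reactants: 7 methyl 3-acetoxy-4-(benzyloxy)-2-methylidenebutanoate
Product: 8 methyl (E)-4-(benzyloxy)-2-[(4,4,5,5-tetramethyl-1,3,2-dioxaborolan-2-yl)methyl]but-2-enoate (CH2OBn trans to the ester and cis to CH2B)
Conditions: B2pin2, CuCl (10 mol%), KOAc, LiCl, DMF, rt
Reagents that add atoms: bis(pinacolato)diboron, CC1(C)OB(OC1(C)C)B1OC(C)(C)C(C)(C)O1
Why: Copper-catalysed SN2' borylation (Miyaura-type allylic borylation): the boryl-copper species adds to the acrylate terminus with loss of acetate, which erases the carbinol centre and should give the trisubstituted alkene with CH2OBn trans to the ester, the geometry that minimises allylic strain; a minor geometric isomer would be removed by chromatography.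

Step 6
Reactants: 3 bis-TIPS bivanillin; 8 allylboronate (2.6 equiv)
Product: 10 bis-homoallylic alcohol diester (core of 3; each formyl group replaced by a (1R,2R)-2-[(benzyloxy)methyl]-1-hydroxy-3-(methoxycarbonyl)but-3-en-1-yl group), via bis-O-pinacolboryl adduct 9 (not isolated)
Conditions: 8 (2.6 equiv), (R)-TRIP phosphoric acid [(R)-3,3'-bis(2,4,6-triisopropylphenyl)-1,1'-binaphthyl-2,2'-diyl hydrogen phosphate] (10 mol%), 4 Å MS, toluene, 0 °C → rt; then aq. NaHCO3
Reagents that add atoms: allylboronate 8 (second equivalent), COC(=O)/C(CB1OC(C)(C)C(C)(C)O1)=C/COCc1ccccc1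
Why: Chiral-phosphoric-acid-catalysed allylboration of an aromatic aldehyde, one molecule of 8 adding to each formyl group through a closed six-membered chair transition state: the γ-carbon bonds to the formyl carbon, the CH2OBn group (cis to CH2B) sits axial and so gives the 1,2-syn relationship (the future cis C2/C3 of the oxolane), while the (R)-configured catalyst, hydrogen-bonded to a boronate oxygen and the formyl hydrogen, directs attack to the re face (the sense known for aryl aldehydes with this catalyst) and sets the (R) carbinol centres; the two-fold addition raises the optical purity of the C2-symmetric product because mismatched additions end in the separable meso isomer.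

Step 7
Reactants: 10 bis-homoallylic alcohol diester
Product: 11 bis-allylic diol (core of 3; each ring carries a (1R,2R)-2-[(benzyloxy)methyl]-1-hydroxy-3-(hydroxymethyl)but-3-en-1-yl group)
Conditions: i-Bu2AlH (8 equiv), CH2Cl2, −78 → −20 °C; aq. potassium sodium tartrate
Reagents that add atoms: none
Why: 1,2-Reduction of the α-substituted acrylate by the aluminium hydride gives the allylic alcohol without touching the stereocentres or the silyl and benzyl ethers, and any α-methylene lactone formed by lactonisation of 10 is reduced to the same diol.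

Step 8
Reactants: 11 bis-allylic diol; 12 p-toluenesulfonyl chloride (2.1 equiv)
Product: 14 bis(4-methylideneoxolane) (core of 3; each ring carries a (2R,3R)-3-[(benzyloxy)methyl]-4-methylideneoxolan-2-yl group; aryl cis to CH2OBn), via bis-allylic tosylate 13 (not isolated)
Conditions: TsCl (2.1 equiv), Et3N, DMAP (cat.), CH2Cl2, −20 °C; then NaH, THF, 0 °C → rt
Reagents that add atoms: none
Why: Chemoselective sulfonylation of the unhindered primary allylic hydroxyl followed by intramolecular Williamson etherification (5-exo-tet SN2 at the allylic CH2 by the secondary alkoxide): the benzylic C–O bond is never broken, so the carbinol configuration is retained and the kinetically set 2,3-cis oxolane results, while the benzyl ether on the C3 arm can neither migrate nor compete.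

Step 9
Reactants: 14 bis(4-methylideneoxolane)
Product: 15 bis-spiroepoxide (core of 3; each ring carries a (3R,6R,7R)-7-[(benzyloxy)methyl]-1,5-dioxaspiro[2.4]heptan-6-yl group; epoxide oxygen trans to CH2OBn)
Conditions: mCPBA (2.4 equiv), NaHCO3, CH2Cl2, 0 °C
Reagents that add atoms: meta-chloroperoxybenzoic acid, OOC(=O)c1cccc(Cl)c1
Why: Prilezhaev epoxidation: the peracid approaches the exocyclic alkene from the ring face opposite to the cis C2 aryl and C3 CH2OBn groups (no free hydroxyl is present to direct it), so the epoxide oxygen ends trans and the epoxide CH2 cis to CH2OBn, which fixes the configuration of the future C4 carbinol.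

Step 10
Reactants: 16 4-bromo-2-methoxyphenol
Product: 17 1-(benzyloxy)-4-bromo-2-methoxybenzene
Conditions: BnBr, K2CO3, DMF, rt
Reagents that add atoms: benzyl bromide, BrCc1ccccc1
Why: Williamson ether synthesis on the phenoxide; the benzyl ether survives Grignard formation and the Lewis acid of step 14 and is removed in the last step.

Step 11
Reactants: 15 bis-spiroepoxide; 17 1-(benzyloxy)-4-bromo-2-methoxybenzene (3 equiv)
Product: 19 silyl-protected bis-oxolane (core of 3; each ring carries a (2R,3R,4S)-4-[4-(benzyloxy)-3-methoxybenzyl]-3-[(benzyloxy)methyl]-4-hydroxyoxolan-2-yl group), via arylmagnesium bromide 18 (not isolated)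
Conditions: 17 (3 equiv), Mg, THF, 40 °C; then CuBr·SMe2 (20 mol%), 15 (1 equiv), THF, −30 → 0 °C; aq. NH4Cl
Reagents that add atoms: 1-(benzyloxy)-4-bromo-2-methoxybenzene 17 (second equivalent, used as its Grignard reagent 18), COc1cc(Br)ccc1OCc1ccccc1
Why: Grignard formation followed by copper-catalysed SN2 opening of each 2,2-disubstituted epoxide at its CH2 terminus, one aryl group being delivered to each of the two epoxides: the spiro C–O bond is not touched, so the tertiary hydroxyl keeps the configuration set in step 9 (trans to CH2OBn) and the new benzyl group ends cis to the C3 CH2OBn and C2 aryl groups.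

Step 12
Reactants: 19 silyl-protected bis-oxolane
Product: 20 bis-oxolane biaryl diol (19 with both silyl ethers cleaved to free 6,6'-phenols)
Conditions: Bu4NF, AcOH (1:1, 2.4 equiv), THF, 0 °C → rt
Reagents that add atoms: none
Why: Fluoride-mediated cleavage of the aryl silyl ethers (strong Si–F bond, phenoxide leaving group) under buffered, non-ionising conditions frees the two biaryl phenols while the benzyl ethers, tertiary alcohols and cis C2 centres stay intact.

Step 13
Reactants: 20 bis-oxolane biaryl diol; 12 p-toluenesulfonyl chloride (1.0 equiv)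
Product: 21 bis-oxolane monotosylate (20 with one of the two biaryl phenols as its p-toluenesulfonate)
Conditions: TsCl (1.0 equiv), K2CO3 (1.1 equiv), acetone, 0 °C → rt
Reagents that add atoms: none
Why: Monosulfonylation of a 2,2'-biphenol: the first phenol is unusually acidic because its anion is hydrogen-bonded to the neighbouring hydroxyl, and once it is tosylated the remaining hydroxyl is less acidic and more hindered, so one equivalent of base and sulfonyl chloride should stop at the monotosylate, the tertiary alcohols being inert and unreacted 20 being recycled.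

Step 14
Reactants: 21 bis-oxolane monotosylate
Product: 22 oxolane–tetralin monotosylate (the ring with the tosylate keeps its (2R,3R,4S)-oxolane; the ring with the free phenol now carries a (1S,2S,3S)-7-(benzyloxy)-2-[(benzyloxy)methyl]-3-hydroxy-3-(hydroxymethyl)-6-methoxy-1,2,3,4-tetrahydronaphthalen-1-yl group)
Conditions: BF3·OEt2 (1.5 equiv), CH2Cl2 (high dilution), −40 → 0 °C; aq. NaHCO3
Reagents that add atoms: none
Why: BF3 coordinates O1 of the oxolane whose C2 aryl group carries the free para-hydroxyl; the benzylic C2–O1 bond ionises to a para-hydroxybenzyl cation (a protonated para-quinone methide) and the C5 oxygen is released as the future C3 hydroxymethyl group. The closest known reaction is the acid-mediated change of 2-aryl-4-benzyl-oxolane lignans into 1-aryltetralins, an intramolecular Friedel–Crafts alkylation. The six-membered carbocycle (C1, C2, C3, C4, C4a, C8a) closes by attack of the benzyl-ring carbon para to its methoxy group on the cationic carbon, which becomes ring atom C1 (6-endo with respect to the attacking arene bond, 6-exo-trig with respect to the quinone-methide C=C); this C–C closure is irreversible whereas re-closure to the oxolane is reversible, so the material should funnel to the tetralin. The cation is planar, so the new C1 centre is set by the existing C2 centre in a chair-like transition state with the aryl and CH2OBn groups both pseudo-equatorial, giving the 1,2-trans product (1S), which is also the more stable epimer. Site selectivity rests on the para-oxygen of the two C2 aryl groups: the tosyloxy group cannot stabilise a benzylic cation, so the second oxolane and its cis C2/C3 relationship survive, and the benzyl ethers and tertiary alcohols tolerate the cold Lewis acid.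

Step 15
Reactants: 22 oxolane–tetralin monotosylate
Product: 23 oxolane–tetralin tetrabenzyl ether (22 with the tosylate cleaved to the free phenol)
Conditions: Mg turnings, MeOH, rt (sonication)
Reagents that add atoms: none
Why: Reductive cleavage of the aryl sulfonate S–O bond by electron transfer from magnesium in methanol frees the phenol under non-acidic conditions, so the now activated cis oxolane is not ionised.

Step 16
Reactants: 23 oxolane–tetralin tetrabenzyl ether
Product: 24 CNP0344108.1 (target)
Conditions: H2 (1 atm), Pd/C (10 wt%), EtOAc/MeOH, rt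
Reagents that add atoms: none
Why: Hydrogenolysis of the four O-benzyl ethers over palladium under neutral conditions; the cyclic benzylic ether and the doubly benzylic C1–H bond should be cleaved far more slowly than O-benzyl groups, and no acid is present that could epimerise C2 of the oxolane.

Compound list
1 | vanillin | COc1cc(C=O)ccc1O | starting material
2 | 5,5'-bivanillin (6,6'-dihydroxy-5,5'-dimethoxybiphenyl-3,3'-dicarbaldehyde) | COc1cc(C=O)cc(-c2cc(C=O)cc(OC)c2O)c1O | intermediate
3 | 5,5'-dimethoxy-6,6'-bis(triisopropylsilyloxy)biphenyl-3,3'-dicarbaldehyde | COc1cc(C=O)cc(-c2cc(C=O)cc(OC)c2O[Si](C(C)C)(C(C)C)C(C)C)c1O[Si](C(C)C)(C(C)C)C(C)C | intermediate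
4 | benzyloxyacetaldehyde | O=CCOCc1ccccc1 | starting material
5 | methyl acrylate | C=CC(=O)OC | starting material
6 | methyl 4-(benzyloxy)-3-hydroxy-2-methylidenebutanoate (racemic) | C=C(C(=O)OC)C(O)COCc1ccccc1 | intermediate
7 | methyl 3-acetoxy-4-(benzyloxy)-2-methylidenebutanoate (racemic) | C=C(C(=O)OC)C(OC(C)=O)COCc1ccccc1 | intermediate
8 | methyl (E)-4-(benzyloxy)-2-[(4,4,5,5-tetramethyl-1,3,2-dioxaborolan-2-yl)methyl]but-2-enoate | COC(=O)/C(CB1OC(C)(C)C(C)(C)O1)=C/COCc1ccccc1 | intermediate
9 | bis-O-pinacolboryl adduct (10 with both carbinol oxygens bound to pinacolboryl; not isolated) | COc1cc([C@H](OB3OC(C)(C)C(C)(C)O3)[C@@H](COCc3ccccc3)C(=C)C(=O)OC)cc(-c2cc([C@H](OB3OC(C)(C)C(C)(C)O3)[C@@H](COCc3ccccc3)C(=C)C(=O)OC)cc(OC)c2O[Si](C(C)C)(C(C)C)C(C)C)c1O[Si](C(C)C)(C(C)C)C(C)C | intermediate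
10 | C2-symmetric diester: 5,5'-dimethoxy-6,6'-bis(triisopropylsilyloxy)biphenyl-3,3'-diyl core bearing at C3 and C3' a (1R,2R)-2-[(benzyloxy)methyl]-1-hydroxy-3-(methoxycarbonyl)but-3-en-1-yl group | COc1cc([C@H](O)[C@@H](COCc3ccccc3)C(=C)C(=O)OC)cc(-c2cc([C@H](O)[C@@H](COCc3ccccc3)C(=C)C(=O)OC)cc(OC)c2O[Si](C(C)C)(C(C)C)C(C)C)c1O[Si](C(C)C)(C(C)C)C(C)C | intermediate
11 | C2-symmetric tetraol: same core bearing at C3 and C3' a (1R,2R)-2-[(benzyloxy)methyl]-1-hydroxy-3-(hydroxymethyl)but-3-en-1-yl group | COc1cc([C@H](O)[C@@H](COCc3ccccc3)C(=C)CO)cc(-c2cc([C@H](O)[C@@H](COCc3ccccc3)C(=C)CO)cc(OC)c2O[Si](C(C)C)(C(C)C)C(C)C)c1O[Si](C(C)C)(C(C)C)C(C)C | intermediate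
12 | p-toluenesulfonyl chloride | Cc1ccc(S(=O)(=O)Cl)cc1 | starting material
13 | bis-allylic tosylate (11 with both primary allylic hydroxyls as p-toluenesulfonates; not isolated) | COc1cc([C@H](O)[C@@H](COCc3ccccc3)C(=C)COS(=O)(=O)c3ccc(C)cc3)cc(-c2cc([C@H](O)[C@@H](COCc3ccccc3)C(=C)COS(=O)(=O)c3ccc(C)cc3)cc(OC)c2O[Si](C(C)C)(C(C)C)C(C)C)c1O[Si](C(C)C)(C(C)C)C(C)C | intermediate
14 | C2-symmetric bis-oxolane: same core bearing at C3 and C3' a (2R,3R)-3-[(benzyloxy)methyl]-4-methylideneoxolan-2-yl group | COc1cc([C@@H]3OCC(=C)[C@@H]3COCc4ccccc4)cc(-c2cc([C@@H]3OCC(=C)[C@@H]3COCc4ccccc4)cc(OC)c2O[Si](C(C)C)(C(C)C)C(C)C)c1O[Si](C(C)C)(C(C)C)C(C)C | intermediate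
15 | C2-symmetric bis-spiroepoxide: same core bearing at C3 and C3' a (3R,6R,7R)-7-[(benzyloxy)methyl]-1,5-dioxaspiro[2.4]heptan-6-yl group | COc1cc([C@@H]3OC[C@]4(CO4)[C@@H]3COCc4ccccc4)cc(-c2cc([C@@H]3OC[C@]4(CO4)[C@@H]3COCc4ccccc4)cc(OC)c2O[Si](C(C)C)(C(C)C)C(C)C)c1O[Si](C(C)C)(C(C)C)C(C)C | intermediate
16 | 4-bromo-2-methoxyphenol | COc1cc(Br)ccc1O | starting material
17 | 1-(benzyloxy)-4-bromo-2-methoxybenzene | COc1cc(Br)ccc1OCc1ccccc1 | intermediate
18 | [4-(benzyloxy)-3-methoxyphenyl]magnesium bromide (not isolated) | COc1cc([Mg]Br)ccc1OCc1ccccc1 | intermediate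
19 | C2-symmetric bis-oxolane: 5,5'-dimethoxy-6,6'-bis(triisopropylsilyloxy)biphenyl-3,3'-diyl core bearing at C3 and C3' a (2R,3R,4S)-4-[4-(benzyloxy)-3-methoxybenzyl]-3-[(benzyloxy)methyl]-4-hydroxyoxolan-2-yl group | COc1cc([C@@H]3OC[C@](O)(Cc4ccc(OCc5ccccc5)c(OC)c4)[C@@H]3COCc4ccccc4)cc(-c2cc([C@@H]3OC[C@](O)(Cc4ccc(OCc5ccccc5)c(OC)c4)[C@@H]3COCc4ccccc4)cc(OC)c2O[Si](C(C)C)(C(C)C)C(C)C)c1O[Si](C(C)C)(C(C)C)C(C)C | intermediate
20 | bis-oxolane biaryl diol: 19 with free 6,6'-hydroxyls | COc1cc([C@@H]3OC[C@](O)(Cc4ccc(OCc5ccccc5)c(OC)c4)[C@@H]3COCc4ccccc4)cc(-c2cc([C@@H]3OC[C@](O)(Cc4ccc(OCc5ccccc5)c(OC)c4)[C@@H]3COCc4ccccc4)cc(OC)c2O)c1O | intermediate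
21 | bis-oxolane monotosylate (precursor of the key step): 20 with the 6-hydroxyl as p-toluenesulfonate and the 6'-hydroxyl free | COc1cc([C@@H]3OC[C@](O)(Cc4ccc(OCc5ccccc5)c(OC)c4)[C@@H]3COCc4ccccc4)cc(-c2cc([C@@H]3OC[C@](O)(Cc4ccc(OCc5ccccc5)c(OC)c4)[C@@H]3COCc4ccccc4)cc(OC)c2O)c1OS(=O)(=O)c6ccc(C)cc6 | intermediate
22 | oxolane–tetralin monotosylate (product of the key step): tosylated ring with the (2R,3R,4S)-oxolane of 21; free-phenol ring with a (1S,2S,3S)-7-(benzyloxy)-2-[(benzyloxy)methyl]-3-hydroxy-3-(hydroxymethyl)-6-methoxy-1,2,3,4-tetrahydronaphthalen-1-yl group | COc1cc([C@@H]3OC[C@](O)(Cc4ccc(OCc5ccccc5)c(OC)c4)[C@@H]3COCc4ccccc4)cc(-c2cc([C@H]3c4cc(OCc5ccccc5)c(OC)cc4C[C@@](O)(CO)[C@@H]3COCc4ccccc4)cc(OC)c2O)c1OS(=O)(=O)c6ccc(C)cc6 | intermediate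
23 | oxolane–tetralin tetrabenzyl ether: 22 with the tosylate replaced by a free phenol | COc1cc([C@@H]3OC[C@](O)(Cc4ccc(OCc5ccccc5)c(OC)c4)[C@@H]3COCc4ccccc4)cc(-c2cc([C@H]3c4cc(OCc5ccccc5)c(OC)cc4C[C@@](O)(CO)[C@@H]3COCc4ccccc4)cc(OC)c2O)c1O | intermediate
24 | CNP0344108.1 | COc1cc(C[C@@]2(O)CO[C@@H](c3cc(OC)c(O)c(-c4cc([C@H]5c6cc(O)c(OC)cc6C[C@@](O)(CO)[C@@H]5CO)cc(OC)c4O)c3)[C@H]2CO)ccc1O | target

Total step count: 16 steps.
Longest linear sequence: 13 steps (from 4 and 5 through steps 3–9 and 11–16); 12 steps from vanillin.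

Steps most likely to fail

Step 6. The ester-bearing allylboronate is a weak nucleophile, so allyl transfer under Brønsted-acid catalysis may be slow, and an uncatalysed background reaction or isomerisation of the reagent could erode facial and syn selectivity. The fallback moves stereocontrol from the catalyst into the reagent. It sets out from acetate 7 and dialdehyde 3 and comes back at 10. Acetate 7 is borylated with tetrahydroxydiboron (Pd2(dba)3 cat., DMSO) to the allylboronic acid F1, which is esterified with diisopropyl D-tartrate (MgSO4) to the tartrate allylboronate F2. This more Lewis-acidic reagent (2.6 equiv) adds to 3 without catalyst (toluene, 4 Å MS, −78 °C → rt) through the same chair, the (S,S)-tartrate directing attack to the re face, and gives the bis-borate adduct F3, whose hydrolysis gives 10. Induction per site may be only moderate, but the two-fold addition upgrades it because mismatched additions end mainly in the separable meso isomer.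

Step 14. The Lewis acid may cleave benzyl ethers, ionisation may be sluggish, or intermolecular alkylation may compete with ring closure. The fallback changes the order of the endgame so that the rearrangement runs on the unprotected polyphenol, the substitution pattern for which the oxolane-to-tetralin change is established in the monomeric lignans. It sets out from 21 and comes back at target 24. Compound 21 is hydrogenolysed (H2, Pd/C) to the debenzylated monotosylate F4, which is treated with dilute protic acid (HCO2H, or HCl in MeOH, rt) to give the unprotected oxolane–tetralin monotosylate F5. Mg in MeOH then removes the tosylate and gives 24 directly.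

Step 13. Sulfonylation may over- or under-run and leave mixtures of diol, monotosylate and bis-tosylate. The fallback reverses the desymmetrisation, setting out from 20 and coming back at 21. Compound 20 is tosylated exhaustively (excess TsCl, K2CO3, acetone) to the bis-tosylate F6, and one sulfonate is cleaved with one equivalent of KOH in THF/MeOH. The aryloxide formed first shields and deactivates the neighbouring sulfonate, so cleavage should stop at 21.

Further compounds
F1 | step 6 | (E)-[4-(benzyloxy)-2-(methoxycarbonyl)but-2-en-1-yl]boronic acid | COC(=O)/C(CB(O)O)=C/COCc1ccccc1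
F2 | step 6 | diisopropyl (4S,5S)-2-[(E)-4-(benzyloxy)-2-(methoxycarbonyl)but-2-en-1-yl]-1,3,2-dioxaborolane-4,5-dicarboxylate | COC(=O)/C(CB1O[C@H](C(=O)OC(C)C)[C@@H](C(=O)OC(C)C)O1)=C/COCc1ccccc1
F3 | step 6 | bis-borate adduct (10 with both carbinol oxygens bound to the (4S,5S)-tartrate-derived boron) | COc1cc([C@H](OB3O[C@H](C(=O)OC(C)C)[C@@H](C(=O)OC(C)C)O3)[C@@H](COCc3ccccc3)C(=C)C(=O)OC)cc(-c2cc([C@H](OB3O[C@H](C(=O)OC(C)C)[C@@H](C(=O)OC(C)C)O3)[C@@H](COCc3ccccc3)C(=C)C(=O)OC)cc(OC)c2O[Si](C(C)C)(C(C)C)C(C)C)c1O[Si](C(C)C)(C(C)C)C(C)C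
F4 | step 14 | debenzylated monotosylate (21 with all four benzyl ethers cleaved) | COc1cc([C@@H]3OC[C@](O)(Cc4ccc(O)c(OC)c4)[C@@H]3CO)cc(-c2cc([C@@H]3OC[C@](O)(Cc4ccc(O)c(OC)c4)[C@@H]3CO)cc(OC)c2O)c1OS(=O)(=O)c6ccc(C)cc6
F5 | step 14 | unprotected oxolane–tetralin monotosylate (24 with the oxolane-side biaryl phenol as p-toluenesulfonate) | COc1cc([C@@H]3OC[C@](O)(Cc4ccc(O)c(OC)c4)[C@@H]3CO)cc(-c2cc([C@H]3c4cc(O)c(OC)cc4C[C@@](O)(CO)[C@@H]3CO)cc(OC)c2O)c1OS(=O)(=O)c6ccc(C)cc6
F6 | step 13 | bis-tosylate (20 with both biaryl phenols as p-toluenesulfonates) | COc1cc([C@@H]3OC[C@](O)(Cc4ccc(OCc5ccccc5)c(OC)c4)[C@@H]3COCc4ccccc4)cc(-c2cc([C@@H]3OC[C@](O)(Cc4ccc(OCc5ccccc5)c(OC)c4)[C@@H]3COCc4ccccc4)cc(OC)c2OS(=O)(=O)c6ccc(C)cc6)c1OS(=O)(=O)c6ccc(C)cc6
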